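The earlier runs and the new flask were generated by integration for substances that don't exist; scatter was added.

37.8 h of full-strength catalyst: that is what this flask needs to consume half of its starting material.

- south: starting material 10 mM; gas phase 0.52 mM (held); free catalyst 2.5 mol%; run made earlier
- flask: starting material 10 mM; gas phase 0.52 mM (held); free catalyst 5 mol%; time 10 d

- south (time / h: product / %): 2.00: 2.3; 6.00: 6.1; 12.0: 11.6; 15.0: 13.2; 25.0: 20.5

(readings scatter by 1 percentage point)

- at the start none of the gas phase is in solution
- no earlier run changes the charge of free catalyst; that part of a forecast is a guess

- the product standing at 10 d, as a percentage of the starting material charged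
- the change that raises the amount of product at 10 d, in percent of the starting material charged most ("none" if none brings more than 2 percentage points) (spring / dawn / autumn / none)
- amount of product at 10 d, in percent of the starting material charged, after spring

- spring: doubling the saturation concentration of gas phase, all else as stated
- dawn: doubling the transfer coefficient of the gas phase, all else as stated
- autumn: doubling the amount of free catalyst, all else as stated

The last reading of the south run, 20.5% at 25.0 h, reads as a pseudo-first-order constant of 0.00918 h⁻¹. Scaling it with the loading, which is a guess, gives the flask 0.0184 h⁻¹. A catalyst that survives then consumes 98.8% of the starting material in 10 d.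

Now the question turned round: what would hold the flask under half? The constant times the hours of full-strength catalyst must stay below 0.693. The critical catalyst life, the hours of full-strength catalyst that bring the flask to that crossing, is 15.8% of the time allowed. The south readings stop at 25.0 h, short of that span. Their constant slips from 0.0103 h⁻¹ at 12.0 h to 0.00918 h⁻¹, a slip inside the scatter. If full-strength catalyst in this flask lasts just the 25.0 h that the readings cover, the flask consumes 36.9% of its starting material; if it survives, 98.8%. The reckoning here therefore sets no floor at half, and a result under that crossing stays open.

The forecast gives 90% (65% to 99.5%), names spring, and gives 98% after it (84% to 100%), allowing that “mild catalyst decay is also possible”.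

    gas phase ⇌ dissolved gas, rate k1*(csat - [dissolved gas]) (kL = 0.110 min⁻¹)
    starting material + dissolved gas + free catalyst → free catalyst + product (k = 1300 L² mol⁻² min⁻¹)
    dissolved gas → decomposed reagent (k = 1.80 × 10⁻⁴ min⁻¹)
    free catalyst + product → spent catalyst (k = 0.170 L mol⁻¹ min⁻¹)

The flask gives 46.4% product at 10 d. The best change is spring, which brings 60.5%. Free catalyst falls from 64.6% at 1.00 d to 0.940% at 5.00 d, and product reads 46.2% at 5.00 d and 46.4% at 20.0 d. The 49% of starting material left corresponds to 39.3 h of full-strength catalyst, close to the critical 37.8 h.

In a neighbour flask with 20 mol% of free catalyst, the critical life is 9.44 h, a quarter of this flask's. The computed neighbour leaves 18.1% of its starting material and holds 61.9% product, which corresponds to 23.3 h of full-strength catalyst.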